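**Strategy.** The eleven-membered ring (C1 bearing the exocyclic methylene, C2=C3, quaternary C4, C5, carbinol C6, C7, C8(Me)=C9, C10, C11) is opened at the C1–C2 sp2–sp2 bond of its 2-substituted 1,3-diene. One intramolecular Heck reaction of a 2-bromoalkene (C1) with the vinyl group on C4 forms that bond, closes the ring and creates the E C2=C3 olefin; the hydrogen-free C4 leaves only one direction for elimination. The precursor is an acyclic 2-bromo-1,5,11-triene that already carries the C6 stereocentre, the E C8=C9 olefin and the acetyl-protected vanillate ester, so that a single deacetylation follows the ring closure.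

Key step: step 8

Remark: the C6 oxygen is carried through the ring closure as the acetyl-protected vanillate instead of a silyl ether; the aryl acetate is assumed to tolerate anhydrous K2CO3 in MeCN, and its loss would only give 18 early. Counted from the bromoalkene, 16 is a 2-bromododeca-1,5,11-triene. (S)-TRIP is (S)-3,3'-bis(2,4,6-triisopropylphenyl)-1,1'-binaphthalene-2,2'-diyl hydrogen phosphate.

**Step 1**
Reactants: 1 methyl 3,3-dimethylpent-4-enoate
Product: 3 3,3-dimethylpent-4-enal, via aluminium hemiacetal 2 (not isolated)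
Conditions: i-Bu2AlH (1.05 equiv), toluene, −78 °C; MeOH, then aq. potassium sodium tartrate; dried toluene solution carried forward
Reagents that add atoms: none
Why: Partial ester reduction with diisobutylaluminium hydride: at −78 °C the tetrahedral aluminium hemiacetal 2 persists until hydrolysis, so the aldehyde never meets hydride, the isolated vinyl group is inert, and the volatile aldehyde is kept in solution.

**Step 2**
Reactants: 3 3,3-dimethylpent-4-enal; 4 allenylboronic acid pinacol ester
Product: 6 (S)-6,6-dimethyloct-7-en-1-yn-4-ol, via pinacol borate ester 5 (not isolated)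
Conditions: (S)-TRIP (10 mol%), 4 Å molecular sieves, toluene, −20 °C; aq. NaHCO3
Reagents that add atoms: none
Why: Chiral phosphoric acid-catalysed asymmetric propargylation of an aldehyde with an allenylboronate through a closed six-membered SE2' transition state (acid bound to a boronate oxygen and to the formyl hydrogen); the (S)-acid is chosen to deliver the propargyl group to the Si face of 3, which sets the carbinol centre (later ring atom C6) as S.

**Step 3**
Reactants: 6 (S)-6,6-dimethyloct-7-en-1-yn-4-ol
Product: 8 (4R,1E)-1-iodo-2,6,6-trimethylocta-1,7-dien-4-ol, via alkenylalane 7 (not isolated)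
Conditions: Me3Al (3 equiv), Cp2ZrCl2 (0.25 equiv), CH2Cl2, 0 → 23 °C; then I2 (1.05 equiv), THF, −30 °C; aq. potassium sodium tartrate, Na2S2O3
Reagents that add atoms: trimethylaluminium, C[Al](C)C; iodine, I-I
Why: Cp2ZrCl2-catalysed syn-carboalumination of the terminal alkyne (Negishi carboalumination), with the hydroxyl masked in situ as its aluminium alkoxide, puts methyl on the internal carbon and aluminium cis to it, and iodinolysis with retention should give the E iodoalkene; the hindered vinyl group and the stereocentre are untouched, and the descriptor changes to R only because the iodoalkenyl arm now ranks higher.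

**Step 4**
Reactants: 9 vanillic acid
Product: 10 4-acetoxy-3-methoxybenzoic acid
Conditions: Ac2O, pyridine, 23 °C; then H2O, aq. HCl
Reagents that add atoms: acetic anhydride, CC(=O)OC(C)=O
Why: O-Acetylation of the phenol with acetic anhydride; any mixed anhydride at the carboxyl group is hydrolysed in the aqueous quench, and the masked phenol cannot self-acylate in step 5.

**Step 5**
Reactants: 8 (4R,1E)-1-iodo-2,6,6-trimethylocta-1,7-dien-4-ol; 10 4-acetoxy-3-methoxybenzoic acid
Product: 12 (4R,1E)-1-iodo-2,6,6-trimethylocta-1,7-dien-4-yl 4-acetoxy-3-methoxybenzoate, via acid chloride 11 (not isolated)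
Conditions: 10, (COCl)2, DMF (cat.), CH2Cl2, 0 → 23 °C, evaporate; then 8, Et3N, DMAP (0.1 equiv), CH2Cl2, 0 → 23 °C
Reagents that add atoms: none
Why: Acid chloride formation followed by DMAP-catalysed acylation of the secondary alcohol, which occurs at oxygen and so retains the configuration; the ester then protects the C6 oxygen through both palladium-catalysed steps.

**Step 6**
Reactants: 13 3-bromobut-3-en-1-ol
Product: 14 2-bromo-4-iodobut-1-ene
Conditions: I2, PPh3, imidazole, CH2Cl2, 0 → 23 °C
Reagents that add atoms: iodine, I-I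
Why: Appel-type iodination of the primary alcohol by SN2 displacement of the alkoxyphosphonium ion; the 2-bromoalkene is inert.

**Step 7**
Reactants: 12 (4R,1E)-1-iodo-2,6,6-trimethylocta-1,7-dien-4-yl 4-acetoxy-3-methoxybenzoate; 14 2-bromo-4-iodobut-1-ene
Product: 16 (5S,7E)-11-bromo-3,3,7-trimethyldodeca-1,7,11-trien-5-yl 4-acetoxy-3-methoxybenzoate, via alkylzinc iodide 15 (not isolated)
Conditions: 14 (1.5 equiv), Zn dust (activated with BrCH2CH2Br and Me3SiCl), LiCl, THF, 40 °C; then 12, Pd(PPh3)4 (5 mol%), THF, 23 °C
Reagents that add atoms: none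
Why: Negishi sp3–sp2 cross-coupling: zinc inserts only into the primary C–I bond of 14, and zerovalent palladium adds to the alkenyl iodide of 12 far faster than to a 1,1-disubstituted alkenyl bromide at 23 °C, so the C9–C10 bond should form with retention of the E geometry while both esters tolerate the mild zinc reagent.

**Step 8**
Reactants: 16 (5S,7E)-11-bromo-3,3,7-trimethyldodeca-1,7,11-trien-5-yl 4-acetoxy-3-methoxybenzoate
Product: 17 (1S,3E,8E)-3,10,10-trimethyl-7-methylidenecycloundeca-3,8-dien-1-yl 4-acetoxy-3-methoxybenzoate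
Conditions: Pd(OAc)2 (0.2 equiv), P(o-tol)3 (0.4 equiv), K2CO3 (3 equiv), MeCN, 80 °C, slow addition of 16 to 0.002 M
Reagents that add atoms: none
Why: Zerovalent palladium, formed in situ from Pd(OAc)2 and P(o-tol)3, inserts into the C1–Br bond, the alkenylpalladium bromide adds syn across the vinyl group on C4 with C1 bonding to the terminal carbon C2, and syn β-hydride elimination of a C2–H releases the diene while K2CO3 takes up HBr. The closest known reaction type is the endo-selective macrocyclic Heck coupling of alkenyl halides with terminal alkenes to give 1,3-dienes, run here at high dilution. The single ring is closed in the 11-endo-trig mode. No stereocentre is created; the E geometry of C2=C3 should follow from syn elimination through the less strained ring conformer, and C6 and the C8=C9 geometry are untouched. Bonding at C2 and not C3 is secured by the neopentyl-like C4 next to C3, the hydrogen-free C4 blocks elimination in the other direction and chain walking, and the trisubstituted C8=C9 olefin could only be reached by a four-membered exo or five-membered endo closure, so it should not compete.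

**Step 9**
Reactants: 17 (1S,3E,8E)-3,10,10-trimethyl-7-methylidenecycloundeca-3,8-dien-1-yl 4-acetoxy-3-methoxybenzoate
Product: 18 (1S,3E,8E)-3,10,10-trimethyl-7-methylidenecycloundeca-3,8-dien-1-yl 4-hydroxy-3-methoxybenzoate
Conditions: pyrrolidine (3 equiv), CH2Cl2, 0 → 23 °C
Reagents that add atoms: none
Why: Chemoselective aminolysis of the aryl acetate, a phenyl ester far more electrophilic than the electron-rich secondary alkyl benzoate, under acid-free conditions that spare the triene, which is prone to transannular cyclisation.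

**Compound list**
1 | methyl 3,3-dimethylpent-4-enoate | C=CC(C)(C)CC(=O)OC | starting material
2 | diisobutylaluminium 1-methoxy-3,3-dimethylpent-4-en-1-olate (aluminium hemiacetal) | C=CC(C)(C)CC(OC)O[Al](CC(C)C)CC(C)C | intermediate
3 | 3,3-dimethylpent-4-enal | C=CC(C)(C)CC=O | intermediate
4 | allenylboronic acid pinacol ester | C=C=CB1OC(C)(C)C(C)(C)O1 | starting material
5 | (S)-2-[(6,6-dimethyloct-7-en-1-yn-4-yl)oxy]-4,4,5,5-tetramethyl-1,3,2-dioxaborolane (pinacol borate ester) | C=CC(C)(C)C[C@@H](OB1OC(C)(C)C(C)(C)O1)CC#C | intermediate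
6 | (S)-6,6-dimethyloct-7-en-1-yn-4-ol | C=CC(C)(C)C[C@@H](O)CC#C | intermediate
7 | dimethylaluminium alkoxide of (1E)-1-(dimethylalumanyl)-2,6,6-trimethylocta-1,7-dien-4-ol, configuration at C4 as in 6 (alkenylalane) | C=CC(C)(C)C[C@@H](O[Al](C)C)C/C(C)=C/[Al](C)C | intermediate
8 | (4R,1E)-1-iodo-2,6,6-trimethylocta-1,7-dien-4-ol | C=CC(C)(C)C[C@@H](O)C/C(C)=C/I | intermediate
9 | vanillic acid (4-hydroxy-3-methoxybenzoic acid) | COc1cc(C(=O)O)ccc1O | starting material
10 | 4-acetoxy-3-methoxybenzoic acid | COc1cc(C(=O)O)ccc1OC(C)=O | intermediate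
11 | 4-acetoxy-3-methoxybenzoyl chloride | COc1cc(C(=O)Cl)ccc1OC(C)=O | intermediate
12 | (4R,1E)-1-iodo-2,6,6-trimethylocta-1,7-dien-4-yl 4-acetoxy-3-methoxybenzoate | C=CC(C)(C)C[C@@H](OC(=O)c1ccc(OC(C)=O)c(OC)c1)C/C(C)=C/I | intermediate
13 | 3-bromobut-3-en-1-ol | C=C(Br)CCO | starting material
14 | 2-bromo-4-iodobut-1-ene | C=C(Br)CCI | intermediate
15 | (3-bromobut-3-en-1-yl)zinc iodide | C=C(Br)CC[Zn]I | intermediate
16 | (5S,7E)-11-bromo-3,3,7-trimethyldodeca-1,7,11-trien-5-yl 4-acetoxy-3-methoxybenzoate | C=CC(C)(C)C[C@@H](OC(=O)c1ccc(OC(C)=O)c(OC)c1)C/C(C)=C/CCC(Br)=C | intermediate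
17 | (1S,3E,8E)-3,10,10-trimethyl-7-methylidenecycloundeca-3,8-dien-1-yl 4-acetoxy-3-methoxybenzoate | C=C1/C=C/C(C)(C)C[C@@H](OC(=O)c2ccc(OC(C)=O)c(OC)c2)C/C(C)=C/CC1 | intermediate
18 | (1S,3E,8E)-3,10,10-trimethyl-7-methylidenecycloundeca-3,8-dien-1-yl 4-hydroxy-3-methoxybenzoate | C=C1/C=C/C(C)(C)C[C@@H](OC(=O)c2ccc(O)c(OC)c2)C/C(C)=C/CC1 | target

**Totals.** Total step count: 9. Longest linear sequence: 7 steps (1, 2, 3, 5, 7, 8, 9) from 1.

**Steps most likely to fail**

1. Step 8. Closure of the strained eleven-membered ring is slow, so intermolecular coupling and oligomerisation may compete, the long-lived alkenylpalladium may be protodebrominated, and palladium hydride re-addition may move the exocyclic double bond into the ring or scramble the C2=C3 geometry. Fallback, setting out from 16: Stille coupling with Bu3SnCH=CH2 (Pd(PPh3)4, toluene, 90 °C) should give the 2-substituted buta-1,3-diene (5S,7E)-3,3,7-trimethyl-11-methylidenetrideca-1,7,12-trien-5-yl 4-acetoxy-3-methoxybenzoate F1. Ring-closing ene–diene metathesis of F1 (second-generation Grubbs catalyst, CH2Cl2, 40 °C, 0.001 M) between the monosubstituted diene terminus and the vinyl group on C4 expels ethylene and returns to the route at 17.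

2. Step 7. The iodide-over-bromide selectivity may erode: oxidative addition into the alkenyl bromide of the zinc reagent or of the product would lead to oligomerisation and double coupling. Fallback, setting out from 12: a zinc reagent without a second halide, [4-(trimethylsilyl)but-3-yn-1-yl]zinc bromide F2, is made from commercial (4-bromobut-1-yn-1-yl)trimethylsilane (Zn dust, LiCl, THF, 50 °C). Negishi coupling with 12 (Pd(PPh3)4, THF, 23 °C) should give (5S,7E)-3,3,7-trimethyl-12-(trimethylsilyl)dodeca-1,7-dien-11-yn-5-yl 4-acetoxy-3-methoxybenzoate F3. Buffered fluoride (Bu4NF, AcOH, THF, 0 °C) frees the terminal alkyne (5S,7E)-3,3,7-trimethyldodeca-1,7-dien-11-yn-5-yl 4-acetoxy-3-methoxybenzoate F4. Syn-bromoboration with B-bromo-9-borabicyclo[3.3.1]nonane (CH2Cl2, 0 °C) gives the (Z)-2-bromoalkenylborane F5, whose protonolysis with AcOH returns to the route at 16.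

3. Step 2. Facial selectivity may be insufficient with this β-branched aliphatic aldehyde, and an uncatalysed background addition may lower it further; the configuration and enantiomeric purity of 6 should be checked before it is carried on, and the antipodal acid used if the opposite sense were found. Fallback, setting out from 3: Corey–Chaykovsky methylenation (trimethylsulfonium iodide, NaH, DMSO–THF) gives racemic 2-(2,2-dimethylbut-3-en-1-yl)oxirane F6. Hydrolytic kinetic resolution with the (salen)Co(OAc) enantiomer that consumes the S epoxide (expected to be the R,R complex; H2O 0.55 equiv) leaves (R)-2-(2,2-dimethylbut-3-en-1-yl)oxirane F7 beside (S)-4,4-dimethylhex-5-ene-1,2-diol F8, which is separated. Opening of F7 at its CH2 terminus with LiC≡CH·H2NCH2CH2NH2 (DMSO, 23 °C) retains the carbinol configuration and returns to the route at 6.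

**Further compounds**
F1 | step 8 | (5S,7E)-3,3,7-trimethyl-11-methylidenetrideca-1,7,12-trien-5-yl 4-acetoxy-3-methoxybenzoate | C=CC(C)(C)C[C@@H](OC(=O)c1ccc(OC(C)=O)c(OC)c1)C/C(C)=C/CCC(=C)C=C
F2 | step 7 | [4-(trimethylsilyl)but-3-yn-1-yl]zinc bromide | C[Si](C)(C)C#CCC[Zn]Br
F3 | step 7 | (5S,7E)-3,3,7-trimethyl-12-(trimethylsilyl)dodeca-1,7-dien-11-yn-5-yl 4-acetoxy-3-methoxybenzoate | C=CC(C)(C)C[C@@H](OC(=O)c1ccc(OC(C)=O)c(OC)c1)C/C(C)=C/CCC#C[Si](C)(C)C
F4 | step 7 | (5S,7E)-3,3,7-trimethyldodeca-1,7-dien-11-yn-5-yl 4-acetoxy-3-methoxybenzoate | C=CC(C)(C)C[C@@H](OC(=O)c1ccc(OC(C)=O)c(OC)c1)C/C(C)=C/CCC#C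
F5 | step 7 | (5S,7E,11Z)-12-(9-borabicyclo[3.3.1]nonan-9-yl)-11-bromo-3,3,7-trimethyldodeca-1,7,11-trien-5-yl 4-acetoxy-3-methoxybenzoate | C=CC(C)(C)C[C@@H](OC(=O)c1ccc(OC(C)=O)c(OC)c1)C/C(C)=C/CC/C(Br)=C/B1C2CCCC1CCC2
F6 | step 2 | racemic 2-(2,2-dimethylbut-3-en-1-yl)oxirane | C=CC(C)(C)CC1CO1
F7 | step 2 | (R)-2-(2,2-dimethylbut-3-en-1-yl)oxirane | C=CC(C)(C)C[C@@H]1CO1
F8 | step 2 | (S)-4,4-dimethylhex-5-ene-1,2-diol | C=CC(C)(C)C[C@H](O)CO
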